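1. A small charge of reagent, 0.0600 M, met 0.10 M of substrate, with 0.0100 M of base beside it. I had this flask followed so far and had to say what it held at 2.5 d and which remedy paid.

- west: substrate 0.10 M; reagent 0.060 M; base 0.010 M; the very flask that is asked about, followed so far
- flask: substrate 0.10 M; reagent 0.0600 M; base 0.0100 M; time 2.5 d

west run (percent of the substrate charged)

| time / h | product / % | substrate / % |
|---|---|---|
| 5.00 | 0 | 99 |
| 8.00 | 4 | 98 |
| 12.0 | 0 | 98 |
| 20.0 | 57 | 46 |
| 40.0 | 56 | 41 |
| 60.0 | 60 | 40 |

(scatter of a reading: 2 percentage points)

- product taken out counts as made
- steps thought possible: substrate + reagent + released group -> product + 2 released group; released group -> by-product carried off; substrate + reagent -> product + released group; base + released group <-> salt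
- additions bring no volume worth counting

- Wednesday's: at 2.5 d add substrate, 50.0% of the amount charged, then wait 20 h
- Friday's: at 2.5 d add reagent, 100% of the amount charged, then wait 20 h
- Tuesday's: at 2.5 d add base, 100% of the amount charged, then wait 20 h
- Saturday's: at 2.5 d take out 90% of the product then present, then wait 20 h
- Thursday's: change nothing and wait 20 h more

* product, in percent of the substrate first charged, at 2.5 d
* the remedy with the largest gain of product, or "none" below 2 percentage points (Wednesday's / Friday's / Tuesday's / Saturday's / Thursday's / none)
* product present, with what was taken out counted in, in percent of the substrate first charged, after Wednesday's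
* product present, with what was taken out counted in, in percent of the substrate first charged, after Friday's

2. Both product-forming steps on the list take one reagent per product. So I reckoned first the reagent ceiling, the product that the charged reagent can pay for, c(reagent) charged over c(substrate) first charged, the limiting reagent's allowance: 60.0%.

3. The first instants: up to 12.0 h product read 0%, 4%, 0%, each with a scatter of 2 percentage points, and substrate read 98%. Little was happening.

4. The middle: by 20.0 h product read 57% and substrate 46%. A lag and then a leap: I read that as autocatalysis, the step in which released group makes more of itself.

5. The end: at 60.0 h product read 60%, level with the ceiling, while substrate stayed at 40%. The flask had stalled with substrate unused.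

6. My reckoning: product now at the ceiling, 60.0%. Wednesday's, Tuesday's, Saturday's and Thursday's bring no reagent, so the ceiling stays. Friday's lifts it to 120%, above the substrate charged, so I took 100% as its target.

7. The forecast gave 59% now, Friday's as best, 59% after Wednesday's and 88% after Friday's, lower than my target, warning: “If it has been carried off, a new induction period could consume most of the 20 h.”

8. The flask gave 60.0% now and 60.0% after Wednesday's. Friday's was best, with a gain of 38 points, reaching 98.4%.

    substrate + reagent + released group → product + 2 released group (k = 0.390 M⁻² s⁻¹)
    released group → by-product carried off (k = 1.20 × 10⁻⁴ s⁻¹)
    substrate + reagent → product + released group (k = 6.10 × 10⁻⁷ M⁻¹ s⁻¹)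
    base + released group ⇌ salt, settled at all times (K = 3200 M⁻¹)

The flask stopped at its ceiling, with 0.0270% of its reagent left at 60.0 h. The falling level of reagent is the main reason: the same run without that fall reached 100%, against 60.0%. After Friday's, the ceiling of this flask stood at 120%, above the substrate charged, and the flask gave 98.4%. The neighbour charged with 0.024 M of reagent has a ceiling of 24.0%, and at 2.5 d it held 22.9% product with 4.4% of its reagent left.

The numbers in the tables are calculated for an exercise; noise was put on by code.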